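**Retrosynthetic overview**
- Target ⇐ removal of four MOM ethers from the fully protected 6‑lavandulylflavone.
- The 4‑pyranone is the only ring made (both benzene rings are bought). It is closed last, in one flask, led by C–O bond formation: a propiolate oxygen adds to an A‑ring aryne (C8a–O1), then O→C acyl shift (C4a–C4), then 6‑endo closure (O1–C2).
- Aryne precursor ⇐ 5‑chlororesorcinol bis‑MOM ether + (R)‑lavandulyl iodide by directed metalation between the two OMOM groups. The chloride para to the side chain fixes where O1 enters, so the side chain can only end up at C6.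
- Propiolate ⇐ 2,4‑dihydroxybenzaldehyde (MOM protection, alkyne homologation) + CO2.
- The single stereocentre is bought with (R)‑lavandulol and is never a reacting centre.

Assumption: (R)‑(−)‑lavandulol is bought enantiopure; it has the same spatial arrangement as the target side chain, whose descriptor reads (S) only because CH2Ar ranks below isopropenyl.

Abbreviations: MOM = methoxymethyl; lavandulyl = 5‑methyl‑2‑(prop‑1‑en‑2‑yl)hex‑4‑en‑1‑yl; LiTMP = lithium 2,2,6,6‑tetramethylpiperidide.

**Route**

Step 1
Reactants: 1 5-chlororesorcinol (5-chlorobenzene-1,3-diol)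
Product: 2 1-chloro-3,5-bis(methoxymethoxy)benzene
Conditions: MOMCl, K2CO3, acetone, reflux
Reagents that add atoms: chloromethyl methyl ether (MOMCl), COCCl
Why: Williamson-type O-alkylation of both phenols gives the bis-acetal whose OMOM groups later direct metalation; no stereocentre is involved.

Step 2
Reactants: 3 (R)-lavandulol [(2R)-5-methyl-2-(prop-1-en-2-yl)hex-4-en-1-ol]
Product: 4 (R)-lavandulyl iodide [(3R)-3-(iodomethyl)-2,6-dimethylhepta-1,5-diene]
Conditions: I2, PPh3, imidazole, CH2Cl2, 0 °C → rt
Reagents that add atoms: iodine, II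
Why: Appel-type iodination (SN2 displacement of the alkoxyphosphonium at the primary CH2); the stereocentre is not a reacting centre, so the configuration of the bought alcohol is kept.

Step 3
Reactants: 2 1-chloro-3,5-bis(methoxymethoxy)benzene; 4 (R)-lavandulyl iodide
Product: 7 5-chloro-1,3-bis(methoxymethoxy)-2-[(2S)-5-methyl-2-(prop-1-en-2-yl)hex-4-en-1-yl]benzene, via aryllithium 5 (not isolated), via arylmagnesium bromide 6 (not isolated)
Conditions: s-BuLi, TMEDA, THF, −78 °C; MgBr2·OEt2, −78 → −20 °C; then 4, Li2CuCl4 (5 mol %), −20 °C → rt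
Reagents that add atoms: none
Why: Directed ortho-metalation at the carbon flanked by both OMOM groups (para to Cl), transmetalation to the less basic Grignard and Kochi-type copper-catalysed sp2–sp3 coupling at the primary CH2–I; the stereocentre is one carbon away from the reacting centre and is carried through unchanged.

Step 4
Reactants: 8 2,4-dihydroxybenzaldehyde
Product: 9 2,4-bis(methoxymethoxy)benzaldehyde
Conditions: MOMCl, K2CO3, acetone, reflux
Reagents that add atoms: chloromethyl methyl ether (MOMCl), COCCl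
Why: Williamson-type O-alkylation of both phenols (the chelated 2-OH needs the excess reagent and reflux); no stereocentre is involved.

Step 5
Reactants: 9 2,4-bis(methoxymethoxy)benzaldehyde
Product: 10 1-ethynyl-2,4-bis(methoxymethoxy)benzene
Conditions: Bestmann–Ohira reagent, K2CO3, MeOH, rt
Reagents that add atoms: dimethyl (1-diazo-2-oxopropyl)phosphonate (Bestmann–Ohira reagent), CC(=O)C(=[N+]=[N-])P(=O)(OC)OC
Why: Seyferth–Gilbert homologation in its Ohira–Bestmann form: the diazomethylphosphonate anion made in situ adds to the aldehyde, and loss of phosphate and N2 followed by 1,2-H shift gives the terminal alkyne; MOM ethers tolerate K2CO3/MeOH.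

Step 6
Reactants: 10 1-ethynyl-2,4-bis(methoxymethoxy)benzene; 7 5-chloro-1,3-bis(methoxymethoxy)-2-[(2S)-5-methyl-2-(prop-1-en-2-yl)hex-4-en-1-yl]benzene
Product: 14 2-[2,4-bis(methoxymethoxy)phenyl]-5,7-bis(methoxymethoxy)-6-[(2S)-5-methyl-2-(prop-1-en-2-yl)hex-4-en-1-yl]-4H-chromen-4-one, via lithium arylpropiolate 11 (not isolated), via alkoxyaryne 12 (not isolated), via lithium acylphenolate 13 (not isolated)
Conditions: 10 (2 equiv), n-BuLi, THF, −78 °C; CO2 (1 atm), −78 °C → rt, then Ar purge; 7 (1 equiv), DMPU; LiTMP (1.3 equiv, slow addition), −30 °C → rt, then 50 °C; H2O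
Reagents that add atoms: carbon dioxide, O=C=O
Why: Proposed new method: a three-component aryne annulation in which LiTMP removes the proton between Cl and OMOM of 7 and loss of LiCl gives the 3-alkoxyaryne 12; its distortion sends the carboxylate oxygen of 11 to the distal carbon (the former C–Cl carbon, para to the side chain), the ortho-aryl anion so formed attacks the ester carbonyl (anionic ortho-Fries 1,3-O→C acyl shift) to give phenolate ynone 13, and 6-endo-dig oxa-Michael closure in the aprotic medium forms the pyranone with the side chain necessarily at C6; the closest known reaction types are fluoride-triggered aryne insertion into the C–O bond of carboxylic (including alkynoic) acids, amide-base aryne generation from chloroarenes with anionic trapping, and the anionic Fries rearrangement, but their combination with a CO2-derived lithium propiolate and a base-generated polyalkoxyaryne has not been shown; no stereocentre is formed or touched.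

Step 7
Reactants: 14 2-[2,4-bis(methoxymethoxy)phenyl]-5,7-bis(methoxymethoxy)-6-[(2S)-5-methyl-2-(prop-1-en-2-yl)hex-4-en-1-yl]-4H-chromen-4-one
Product: 15 2-(2,4-dihydroxyphenyl)-5,7-dihydroxy-6-[(2S)-5-methyl-2-(prop-1-en-2-yl)hex-4-en-1-yl]-4H-chromen-4-one (target)
Conditions: 3 M aq HCl, MeOH, 45 °C
Reagents that add atoms: none
Why: Acid-catalysed transacetalisation of the four aryl MOM ethers to dimethoxymethane under mild conditions of the kind used for C-prenylated polyphenols; the stereocentre is untouched as long as the isopropenyl group is not protonated.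

**Compound list**

1 | 5-chlororesorcinol (5-chlorobenzene-1,3-diol) | Oc1cc(O)cc(Cl)c1 | starting material
2 | 1-chloro-3,5-bis(methoxymethoxy)benzene | COCOc1cc(Cl)cc(OCOC)c1 | intermediate
3 | (R)-lavandulol, (2R)-5-methyl-2-(prop-1-en-2-yl)hex-4-en-1-ol | C=C(C)[C@@H](CC=C(C)C)CO | starting material
4 | (R)-lavandulyl iodide, (3R)-3-(iodomethyl)-2,6-dimethylhepta-1,5-diene | C=C(C)[C@@H](CC=C(C)C)CI | intermediate
5 | [4-chloro-2,6-bis(methoxymethoxy)phenyl]lithium | [Li]c1c(OCOC)cc(Cl)cc1OCOC | intermediate
6 | [4-chloro-2,6-bis(methoxymethoxy)phenyl]magnesium bromide | Br[Mg]c1c(OCOC)cc(Cl)cc1OCOC | intermediate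
7 | 5-chloro-1,3-bis(methoxymethoxy)-2-[(2S)-5-methyl-2-(prop-1-en-2-yl)hex-4-en-1-yl]benzene | C=C(C)[C@@H](CC=C(C)C)Cc1c(OCOC)cc(Cl)cc1OCOC | intermediate
8 | 2,4-dihydroxybenzaldehyde | O=Cc1ccc(O)cc1O | starting material
9 | 2,4-bis(methoxymethoxy)benzaldehyde | COCOc1ccc(C=O)c(OCOC)c1 | intermediate
10 | 1-ethynyl-2,4-bis(methoxymethoxy)benzene | C#Cc1ccc(OCOC)cc1OCOC | intermediate
11 | lithium 3-[2,4-bis(methoxymethoxy)phenyl]prop-2-ynoate | [Li+].[O-]C(=O)C#Cc1ccc(OCOC)cc1OCOC | intermediate
12 | 3,5-bis(methoxymethoxy)-4-[(2S)-5-methyl-2-(prop-1-en-2-yl)hex-4-en-1-yl]benzyne (1,2-didehydrobenzene) | C=C(C)[C@@H](CC=C(C)C)CC1=C(OCOC)C#CC=C1OCOC | intermediate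
13 | lithium 2-{3-[2,4-bis(methoxymethoxy)phenyl]prop-2-ynoyl}-3,5-bis(methoxymethoxy)-4-[(2S)-5-methyl-2-(prop-1-en-2-yl)hex-4-en-1-yl]phenolate | C=C(C)[C@@H](CC=C(C)C)Cc1c(OCOC)cc([O-])c(C(=O)C#Cc2ccc(OCOC)cc2OCOC)c1OCOC.[Li+] | intermediate
14 | 2-[2,4-bis(methoxymethoxy)phenyl]-5,7-bis(methoxymethoxy)-6-[(2S)-5-methyl-2-(prop-1-en-2-yl)hex-4-en-1-yl]-4H-chromen-4-one | C=C(C)[C@@H](CC=C(C)C)Cc1c(OCOC)cc2oc(-c3ccc(OCOC)cc3OCOC)cc(=O)c2c1OCOC | intermediate
15 | 2-(2,4-dihydroxyphenyl)-5,7-dihydroxy-6-[(2S)-5-methyl-2-(prop-1-en-2-yl)hex-4-en-1-yl]-4H-chromen-4-one | C=C(C)[C@@H](CC=C(C)C)Cc1c(O)cc2oc(-c3ccc(O)cc3O)cc(=O)c2c1O | target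

**Step count and risks**

Total step count: 7. Longest linear sequence: 4 steps (1 → 3 → 6 → 7; the branch 4 → 5 → 6 → 7 is equally long).

Steps most likely to fail:

Step 6 (the proposed new annulation). The lithium carboxylate may be too weak an aryne trap, so that 12 is lost to coupling with still-lithiated 7, to TMP addition or to an ene reaction with a prenyl group. Phenolate 13 could also close 5-exo to an aurone. The fallback uses known chemistry only, sets out from 7 and comes back at 14. Lithiate 7 with LiTMP at −78 °C, where the ortho-lithio chloride does not yet lose LiCl, and acylate with N-methoxy-N-methylacetamide to give 1-{6-chloro-2,4-bis(methoxymethoxy)-3-[(2S)-5-methyl-2-(prop-1-en-2-yl)hex-4-en-1-yl]phenyl}ethan-1-one F3. Protect commercial methyl 2,4-dihydroxybenzoate (MOMCl, K2CO3, acetone) to methyl 2,4-bis(methoxymethoxy)benzoate F4. Claisen condensation of the lithium enolate of F3 (LiHMDS, THF, −78 °C → rt) with F4 gives 1-[2,4-bis(methoxymethoxy)phenyl]-3-{6-chloro-2,4-bis(methoxymethoxy)-3-[(2S)-5-methyl-2-(prop-1-en-2-yl)hex-4-en-1-yl]phenyl}propane-1,3-dione F5. Intramolecular O-arylation of its enolate (K2CO3, CuI, 1,10-phenanthroline, DMF, 110 °C) displaces the chloride and closes the pyranone to 14, with the regiochemistry again fixed by the C–Cl position.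

Step 3. The hindered aryl nucleophile may react slowly with the β-branched iodide, whose allylic β-hydrogen invites E2 elimination to a diene. Any metalation next to chlorine would be lost as aryne on warming. The fallback sets out from 2 and 4 and comes back at 7, replacing substitution by a palladium cross-coupling of reversed polarity. Lithiate 2 as in step 3 and quench with iodine to give 5-chloro-2-iodo-1,3-bis(methoxymethoxy)benzene F1. Insert zinc dust (LiCl, THF, 40 °C) into iodide 4 to give [(2R)-5-methyl-2-(prop-1-en-2-yl)hex-4-en-1-yl]zinc iodide F2. Negishi coupling of F1 with F2 (Pd(OAc)2, SPhos, THF, rt → 40 °C), in which C–I reacts and C–Cl does not, gives 7.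

Step 7. Protic acid can protonate the isopropenyl group next to the freed 5- and 7-hydroxyls and close a 2,2-dimethylchroman, or shift the double bond and erase the stereocentre. The fallback sets out from 14 and comes back at 15. It changes the cleavage mode from Brønsted-acid solvolysis to Lewis-acid-assisted dealkylation by a soft sulfur nucleophile in aprotic medium (ZnBr2, n-PrSH, CH2Cl2, 0 °C, minutes), which removes aryl MOM ethers without a free strong acid; it makes no new isolated compound.

Further compounds
F1 | step 3 | 5-chloro-2-iodo-1,3-bis(methoxymethoxy)benzene | COCOc1cc(Cl)cc(OCOC)c1I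
F2 | step 3 | [(2R)-5-methyl-2-(prop-1-en-2-yl)hex-4-en-1-yl]zinc iodide | C=C(C)[C@@H](CC=C(C)C)C[Zn]I
F3 | step 6 | 1-{6-chloro-2,4-bis(methoxymethoxy)-3-[(2S)-5-methyl-2-(prop-1-en-2-yl)hex-4-en-1-yl]phenyl}ethan-1-one | C=C(C)[C@@H](CC=C(C)C)Cc1c(OCOC)cc(Cl)c(C(C)=O)c1OCOC
F4 | step 6 | methyl 2,4-bis(methoxymethoxy)benzoate | COCOc1ccc(C(=O)OC)c(OCOC)c1
F5 | step 6 | 1-[2,4-bis(methoxymethoxy)phenyl]-3-{6-chloro-2,4-bis(methoxymethoxy)-3-[(2S)-5-methyl-2-(prop-1-en-2-yl)hex-4-en-1-yl]phenyl}propane-1,3-dione | C=C(C)[C@@H](CC=C(C)C)Cc1c(OCOC)cc(Cl)c(C(=O)CC(=O)c2ccc(OCOC)cc2OCOC)c1OCOC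
F0 | step 7 | none | none
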